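Retrosynthesis: the four phenols are unmasked from methyl ethers last. The pyranone is opened at its lactone C–O bond and at C5–C6 (dioxinone dienolate plus arylacetaldehyde), which leaves a tetra-oxygenated benzophenone with a 2-hydroxyethyl arm.
Enabling feature: rings A and B are both 2-acyl-3-alkylresorcinols attached to the same ketone carbon. In each ring, C1 (ketone-bearing) and C2 (alkyl-bearing) are the two carbons of one alkyne of the diynone Et–C≡C–CO–C≡C–CH2CH2OTBS, and C3–C6 (oxygen on C4 and C6) are the four carbons of 1,1-dimethoxy-3-(trimethylsilyloxy)buta-1,3-diene, so four aryl C–C bonds are cut at once.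
Forward: diynone 9 (from but-3-yn-1-ol and but-1-yne) and diene 16 (from acetyl chloride and 1,1-dichloroethene) are joined in step 8, where rings A and B form together. The pyranone ring follows in step 14 by acylketene lactonisation, and BBr3 frees the phenols in step 15.
Stereochemistry: the target has no stereocentre. The carbinol centres of 8 and 30 are racemic and are removed by oxidation.

Key step: step 8

Remark: but-1-yne is a gas (bp 8 °C) and is condensed into THF at −78 °C; 2,2,6-trimethyl-4H-1,3-dioxin-4-one 28 is taken as a commercial reagent.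

Step 1
Reactants: 1 but-3-yn-1-ol
Product: 2 tert-butyl(but-3-yn-1-yloxy)dimethylsilane
Conditions: TBSCl, imidazole, CH2Cl2, 0 °C to rt
Reagents that add atoms: tert-butyldimethylsilyl chloride, CC(C)(C)[Si](C)(C)Cl
Why: Silylation of a primary alcohol with TBSCl/imidazole is routine and leaves the terminal alkyne untouched.

Step 2
Reactants: 2 tert-butyl(but-3-yn-1-yloxy)dimethylsilane
Product: 5 5-[(tert-butyldimethylsilyl)oxy]pent-2-ynal, via lithium acetylide 3 (not isolated), via lithium hemiaminal alkoxide 4 (not isolated)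
Conditions: n-BuLi, THF, −78 °C; DMF, −78 to 0 °C; reverse quench into cold aq KH2PO4
Reagents that add atoms: N,N-dimethylformamide, CN(C)C=O
Why: Formylation of a lithium acetylide with DMF gives the hemiaminal alkoxide 4, which holds until the buffered reverse quench and so should release the ynal without conjugate addition of dimethylamine.

Step 3
Reactants: 6 but-1-yne; 5 5-[(tert-butyldimethylsilyl)oxy]pent-2-ynal
Product: 8 9-[(tert-butyldimethylsilyl)oxy]nona-3,6-diyn-5-ol (racemic), via but-1-yn-1-yllithium 7 (not isolated)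
Conditions: 6, n-BuLi, THF, −78 °C; then 5, −78 °C; aq NH4Cl
Reagents that add atoms: none
Why: 1,2-Addition of an alkynyllithium to an ynal at low temperature is the standard route to bis-propargylic alcohols; the new carbinol centre is racemic and is erased in step 4.

Step 4
Reactants: 8 9-[(tert-butyldimethylsilyl)oxy]nona-3,6-diyn-5-ol
Product: 9 9-[(tert-butyldimethylsilyl)oxy]nona-3,6-diyn-5-one
Conditions: DMP (Dess–Martin periodinane), CH2Cl2, 0 °C to rt; used promptly
Reagents that add atoms: none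
Why: Dess–Martin oxidation of bis-propargylic alcohols to cross-conjugated diynones is well established and mild enough for the silyl ether.

Step 5
Reactants: 10 acetyl chloride; 11 1,1-dichloroethene
Product: 13 4,4-dichlorobut-3-en-2-one, via 4,4,4-trichlorobutan-2-one 12 (not isolated)
Conditions: AlCl3, CH2Cl2, 0 °C to rt; ice/aq HCl; distillation at reduced pressure (loss of HCl)
Reagents that add atoms: none
Why: Friedel–Crafts-type acylation of the alkene at its CH2 terminus gives the beta-trichloro ketone, which should lose HCl readily (E1cB) to the conjugated dichlorovinyl ketone.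

Step 6
Reactants: 13 4,4-dichlorobut-3-en-2-one
Product: 15 4,4-dimethoxybut-3-en-2-one, via 4-chloro-4-methoxybut-3-en-2-one 14 (not isolated)
Conditions: NaOMe (2.2 equiv), MeOH, 0 °C to rt
Reagents that add atoms: sodium methoxide, [Na+].[O-]C
Why: Two successive addition–elimination steps (vinylogous acyl substitution) by methoxide at the beta carbon replace both chlorides.

Step 7
Reactants: 15 4,4-dimethoxybut-3-en-2-one
Product: 16 1,1-dimethoxy-3-(trimethylsilyloxy)buta-1,3-diene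
Conditions: TMSCl, Et3N, ZnCl2 (cat.), Et2O, rt to 35 °C; filtration, distillation
Reagents that add atoms: chlorotrimethylsilane, C[Si](C)(C)Cl
Why: Enol silylation of the methyl ketone (amine base, ZnCl2 catalysis) gives the cross-conjugated 2-silyloxydiene, the methyl group being the only enolisable position.

Step 8
Reactants: 9 9-[(tert-butyldimethylsilyl)oxy]nona-3,6-diyn-5-one; 16 1,1-dimethoxy-3-(trimethylsilyloxy)buta-1,3-diene (two equivalents react)
Product: 24 {2-[2-(tert-butyldimethylsilyloxy)ethyl]-4-hydroxy-6-methoxyphenyl}(2-ethyl-4-hydroxy-6-methoxyphenyl)methanone, via cyclohexadiene adduct 17 (not isolated), via cyclohexadiene adduct 18 (not isolated), via aryl ynone 19 (not isolated), via aryl ynone 20 (not isolated), via cyclohexadiene adduct 21 (not isolated), via cyclohexadiene adduct 22 (not isolated), via bis(trimethylsilyl) ether 23 (not isolated)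
Conditions: 16 (5 equiv, two portions), toluene, 80 to 120 °C, sealed tube; then K2CO3 (cat.), MeOH, 0 °C to rt
Reagents that add atoms: none
Why: Proposed new method: the one-pot twofold benzannulation of a cross-conjugated diynone has not been demonstrated, but each event is the known normal-demand Diels–Alder addition of a 1,1-dialkoxy-3-silyloxybutadiene to an alkynone or alkynoate followed by aromatisation, which is the closest known reaction type. The diene HOMO is largest at its CH2 terminus and the ynone LUMO at the alkyne carbon beta to C=O, so an asynchronous [4+2] addition should join CH2 to the beta carbon and the ketene acetal carbon to the alpha carbon on each alkyne. Ring A and ring B each close in this intermolecular [4+2] mode (four diene carbons plus two alkyne carbons), and each 6,6-dimethoxycyclohexa-1,4-diene then loses methanol by 1,4-elimination to give the arene, the silyl enol ether becoming the para silyloxy group that methanolysis frees. No stereocentre is formed. The step needs regiocontrol on both alkynes, reaction at C≡C in preference to C=O, and a second addition to the intermediate aryl ynone 19 or 20; ynone polarisation sets the first, the absence of any Lewis acid the second, and the third is expected because the new 2,6-disubstituted aryl ring is twisted out of conjugation with the carbonyl group, which keeps the remaining ynone electron-poor while excess diene makes up for what the liberated methanol consumes.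

Step 9
Reactants: 24 {2-[2-(tert-butyldimethylsilyloxy)ethyl]-4-hydroxy-6-methoxyphenyl}(2-ethyl-4-hydroxy-6-methoxyphenyl)methanone
Product: 25 {2-[2-(tert-butyldimethylsilyloxy)ethyl]-4,6-dimethoxyphenyl}(2-ethyl-4,6-dimethoxyphenyl)methanone
Conditions: MeI, K2CO3, acetone, 56 °C
Reagents that add atoms: iodomethane, CI
Why: Williamson O-methylation of two acidic para-acyl phenols; K2CO3 should touch neither the silyl ether nor the hindered ketone.

Step 10
Reactants: 25 {2-[2-(tert-butyldimethylsilyloxy)ethyl]-4,6-dimethoxyphenyl}(2-ethyl-4,6-dimethoxyphenyl)methanone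
Product: 26 2-[2-(2-ethyl-4,6-dimethoxybenzoyl)-3,5-dimethoxyphenyl]ethan-1-ol
Conditions: TBAF, THF, 0 °C to rt; aq NH4Cl
Reagents that add atoms: none
Why: Fluoride-mediated cleavage of a primary TBS ether; the non-acidic conditions avoid ketalisation of the neighbouring diaryl ketone by the freed alcohol.

Step 11
Reactants: 26 2-[2-(2-ethyl-4,6-dimethoxybenzoyl)-3,5-dimethoxyphenyl]ethan-1-ol
Product: 27 [2-(2-ethyl-4,6-dimethoxybenzoyl)-3,5-dimethoxyphenyl]acetaldehyde
Conditions: DMP, NaHCO3, CH2Cl2, 0 °C to rt; used at once without chromatography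
Reagents that add atoms: none
Why: Buffered Dess–Martin oxidation should stop cleanly at the arylacetaldehyde, and the acid-free medium protects this enolisable aldehyde from cyclising onto the ortho ketone.

Step 12
Reactants: 27 [2-(2-ethyl-4,6-dimethoxybenzoyl)-3,5-dimethoxyphenyl]acetaldehyde; 28 2,2,6-trimethyl-4H-1,3-dioxin-4-one
Product: 30 6-{3-[2-(2-ethyl-4,6-dimethoxybenzoyl)-3,5-dimethoxyphenyl]-2-hydroxypropyl}-2,2-dimethyl-4H-1,3-dioxin-4-one (racemic), via lithium dienolate 29 (not isolated)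
Conditions: 28 (3 equiv), LiN(i-Pr)2 (LDA, 3 equiv), THF, −78 °C; then 27, −78 °C; aq NH4Cl at −78 °C
Reagents that add atoms: none
Why: Vinylogous aldol addition of the dioxinone lithium dienolate, which attacks aldehydes through its gamma carbon at −78 °C, while the tetra-ortho-substituted diaryl ketone is too hindered to compete; the racemic carbinol centre is oxidised in step 13.

Step 13
Reactants: 30 6-{3-[2-(2-ethyl-4,6-dimethoxybenzoyl)-3,5-dimethoxyphenyl]-2-hydroxypropyl}-2,2-dimethyl-4H-1,3-dioxin-4-one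
Product: 31 6-{3-[2-(2-ethyl-4,6-dimethoxybenzoyl)-3,5-dimethoxyphenyl]-2-oxopropyl}-2,2-dimethyl-4H-1,3-dioxin-4-one
Conditions: DMP, CH2Cl2, 0 °C to rt
Reagents that add atoms: none
Why: Dess–Martin oxidation of beta-hydroxy dioxinones to beta-keto dioxinones is a standard operation in dioxinone-based polyketide synthesis.

Step 14
Reactants: 31 6-{3-[2-(2-ethyl-4,6-dimethoxybenzoyl)-3,5-dimethoxyphenyl]-2-oxopropyl}-2,2-dimethyl-4H-1,3-dioxin-4-one
Product: 33 6-{[2-(2-ethyl-4,6-dimethoxybenzoyl)-3,5-dimethoxyphenyl]methyl}-4-hydroxy-2H-pyran-2-one, via acylketene 32 (not isolated)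
Conditions: toluene (dilute), 110 °C
Reagents that add atoms: none
Why: Thermal retro-[4+2] loss of acetone gives acylketene 32, which the enol oxygen of the 1,3-related ketone should trap (acylketene lactonisation) to form the 4-hydroxy-2-pyranone under neutral conditions.

Step 15
Reactants: 33 6-{[2-(2-ethyl-4,6-dimethoxybenzoyl)-3,5-dimethoxyphenyl]methyl}-4-hydroxy-2H-pyran-2-one
Product: 34 6-{[2-(2-ethyl-4,6-dihydroxybenzoyl)-3,5-dihydroxyphenyl]methyl}-4-hydroxy-2H-pyran-2-one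
Conditions: BBr3 (excess), CH2Cl2, −78 °C to rt; ice-water
Reagents that add atoms: none
Why: BBr3 ether cleavage (Lewis acid–base complexation, then bromide attack on methyl) should remove all four methyl groups, the two ortho to the ketone fastest through chelation, and 4-hydroxy-2-pyranones are known to tolerate the reagent.

Compound list
1 | but-3-yn-1-ol | C#CCCO | starting material
2 | tert-butyl(but-3-yn-1-yloxy)dimethylsilane | C#CCCO[Si](C)(C)C(C)(C)C | intermediate
3 | lithium 4-[(tert-butyldimethylsilyl)oxy]but-1-yn-1-ide (not isolated) | [Li]C#CCCO[Si](C)(C)C(C)(C)C | intermediate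
4 | lithium 5-[(tert-butyldimethylsilyl)oxy]-1-(dimethylamino)pent-2-yn-1-olate (racemic, not isolated) | [Li]OC(N(C)C)C#CCCO[Si](C)(C)C(C)(C)C | intermediate
5 | 5-[(tert-butyldimethylsilyl)oxy]pent-2-ynal | O=CC#CCCO[Si](C)(C)C(C)(C)C | intermediate
6 | but-1-yne | CCC#C | starting material
7 | but-1-yn-1-yllithium (not isolated) | CCC#C[Li] | intermediate
8 | 9-[(tert-butyldimethylsilyl)oxy]nona-3,6-diyn-5-ol (racemic) | CCC#CC(O)C#CCCO[Si](C)(C)C(C)(C)C | intermediate
9 | 9-[(tert-butyldimethylsilyl)oxy]nona-3,6-diyn-5-one | CCC#CC(=O)C#CCCO[Si](C)(C)C(C)(C)C | intermediate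
10 | acetyl chloride | CC(=O)Cl | starting material
11 | 1,1-dichloroethene | C=C(Cl)Cl | starting material
12 | 4,4,4-trichlorobutan-2-one (not isolated) | CC(=O)CC(Cl)(Cl)Cl | intermediate
13 | 4,4-dichlorobut-3-en-2-one | CC(=O)C=C(Cl)Cl | intermediate
14 | 4-chloro-4-methoxybut-3-en-2-one (E/Z mixture, not isolated) | CC(=O)C=C(Cl)OC | intermediate
15 | 4,4-dimethoxybut-3-en-2-one | CC(=O)C=C(OC)OC | intermediate
16 | 1,1-dimethoxy-3-(trimethylsilyloxy)buta-1,3-diene | C=C(O[Si](C)(C)C)C=C(OC)OC | intermediate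
17 | 5-[(tert-butyldimethylsilyl)oxy]-1-[2-ethyl-6,6-dimethoxy-4-(trimethylsilyloxy)cyclohexa-1,4-dien-1-yl]pent-2-yn-1-one (not isolated) | CCC1=C(C(=O)C#CCCO[Si](C)(C)C(C)(C)C)C(OC)(OC)C=C(O[Si](C)(C)C)C1 | intermediate
18 | 1-{2-[2-(tert-butyldimethylsilyloxy)ethyl]-6,6-dimethoxy-4-(trimethylsilyloxy)cyclohexa-1,4-dien-1-yl}pent-2-yn-1-one (not isolated) | CCC#CC(=O)C1=C(CCO[Si](C)(C)C(C)(C)C)CC(O[Si](C)(C)C)=CC1(OC)OC | intermediate
19 | 5-[(tert-butyldimethylsilyl)oxy]-1-[2-ethyl-6-methoxy-4-(trimethylsilyloxy)phenyl]pent-2-yn-1-one (not isolated) | CCc1cc(O[Si](C)(C)C)cc(OC)c1C(=O)C#CCCO[Si](C)(C)C(C)(C)C | intermediate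
20 | 1-{2-[2-(tert-butyldimethylsilyloxy)ethyl]-6-methoxy-4-(trimethylsilyloxy)phenyl}pent-2-yn-1-one (not isolated) | CCC#CC(=O)c1c(OC)cc(O[Si](C)(C)C)cc1CCO[Si](C)(C)C(C)(C)C | intermediate
21 | {2-[2-(tert-butyldimethylsilyloxy)ethyl]-6,6-dimethoxy-4-(trimethylsilyloxy)cyclohexa-1,4-dien-1-yl}[2-ethyl-6-methoxy-4-(trimethylsilyloxy)phenyl]methanone (not isolated) | CCc1cc(O[Si](C)(C)C)cc(OC)c1C(=O)C1=C(CCO[Si](C)(C)C(C)(C)C)CC(O[Si](C)(C)C)=CC1(OC)OC | intermediate
22 | [2-ethyl-6,6-dimethoxy-4-(trimethylsilyloxy)cyclohexa-1,4-dien-1-yl]{2-[2-(tert-butyldimethylsilyloxy)ethyl]-6-methoxy-4-(trimethylsilyloxy)phenyl}methanone (not isolated) | CCC1=C(C(=O)c2c(OC)cc(O[Si](C)(C)C)cc2CCO[Si](C)(C)C(C)(C)C)C(OC)(OC)C=C(O[Si](C)(C)C)C1 | intermediate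
23 | {2-[2-(tert-butyldimethylsilyloxy)ethyl]-6-methoxy-4-(trimethylsilyloxy)phenyl}[2-ethyl-6-methoxy-4-(trimethylsilyloxy)phenyl]methanone (not isolated) | CCc1cc(O[Si](C)(C)C)cc(OC)c1C(=O)c1c(OC)cc(O[Si](C)(C)C)cc1CCO[Si](C)(C)C(C)(C)C | intermediate
24 | {2-[2-(tert-butyldimethylsilyloxy)ethyl]-4-hydroxy-6-methoxyphenyl}(2-ethyl-4-hydroxy-6-methoxyphenyl)methanone | CCc1cc(O)cc(OC)c1C(=O)c1c(OC)cc(O)cc1CCO[Si](C)(C)C(C)(C)C | intermediate
25 | {2-[2-(tert-butyldimethylsilyloxy)ethyl]-4,6-dimethoxyphenyl}(2-ethyl-4,6-dimethoxyphenyl)methanone | CCc1cc(OC)cc(OC)c1C(=O)c1c(OC)cc(OC)cc1CCO[Si](C)(C)C(C)(C)C | intermediate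
26 | 2-[2-(2-ethyl-4,6-dimethoxybenzoyl)-3,5-dimethoxyphenyl]ethan-1-ol | CCc1cc(OC)cc(OC)c1C(=O)c1c(OC)cc(OC)cc1CCO | intermediate
27 | [2-(2-ethyl-4,6-dimethoxybenzoyl)-3,5-dimethoxyphenyl]acetaldehyde | CCc1cc(OC)cc(OC)c1C(=O)c1c(OC)cc(OC)cc1CC=O | intermediate
28 | 2,2,6-trimethyl-4H-1,3-dioxin-4-one | CC1=CC(=O)OC(C)(C)O1 | starting material
29 | lithium 2,2-dimethyl-6-methylidene-6H-1,3-dioxin-4-olate (not isolated) | C=C1C=C(O[Li])OC(C)(C)O1 | intermediate
30 | 6-{3-[2-(2-ethyl-4,6-dimethoxybenzoyl)-3,5-dimethoxyphenyl]-2-hydroxypropyl}-2,2-dimethyl-4H-1,3-dioxin-4-one (racemic) | CCc1cc(OC)cc(OC)c1C(=O)c2c(OC)cc(OC)cc2CC(O)CC3=CC(=O)OC(C)(C)O3 | intermediate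
31 | 6-{3-[2-(2-ethyl-4,6-dimethoxybenzoyl)-3,5-dimethoxyphenyl]-2-oxopropyl}-2,2-dimethyl-4H-1,3-dioxin-4-one | CCc1cc(OC)cc(OC)c1C(=O)c2c(OC)cc(OC)cc2CC(=O)CC3=CC(=O)OC(C)(C)O3 | intermediate
32 | 6-[2-(2-ethyl-4,6-dimethoxybenzoyl)-3,5-dimethoxyphenyl]hex-1-ene-1,3,5-trione (acylketene, not isolated) | CCc1cc(OC)cc(OC)c1C(=O)c2c(OC)cc(OC)cc2CC(=O)CC(=O)C=C=O | intermediate
33 | 6-{[2-(2-ethyl-4,6-dimethoxybenzoyl)-3,5-dimethoxyphenyl]methyl}-4-hydroxy-2H-pyran-2-one | CCc1cc(OC)cc(OC)c1C(=O)c2c(OC)cc(OC)cc2Cc3cc(O)cc(=O)o3 | intermediate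
34 | 6-{[2-(2-ethyl-4,6-dihydroxybenzoyl)-3,5-dihydroxyphenyl]methyl}-4-hydroxy-2H-pyran-2-one | CCc1cc(O)cc(O)c1C(=O)c1c(O)cc(O)cc1Cc1cc(O)cc(=O)o1 | target

Total step count: 15.
Longest linear sequence: 12 steps (steps 1–4, then 8–15). The diene branch (steps 5–7) joins at step 8.

Steps most likely to fail

1. Step 8 (the step proposed as a new method). The sequence may stall after the first annulation, the diene may be consumed by the methanol that aromatisation liberates, or the diynone may oligomerise on heating before both alkynes have reacted. The fallback builds the two rings in separate Diels–Alder/aromatisation events of the established single-alkyne kind; it sets out from diene 16 and comes back to the route at 25.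
   - Heating 16 with commercial ethyl pent-2-ynoate (neat, about 130 °C) should give the cycloadduct ethyl 2-ethyl-6,6-dimethoxy-4-(trimethylsilyloxy)cyclohexa-1,4-diene-1-carboxylate F1. This loses methanol to ethyl 2-ethyl-6-methoxy-4-(trimethylsilyloxy)benzoate F2, and K2CO3 (cat.)/MeOH frees ethyl 2-ethyl-4-hydroxy-6-methoxybenzoate F3.
   - MeI/K2CO3 gives ethyl 2-ethyl-4,6-dimethoxybenzoate F4, LiAlH4 in THF gives (2-ethyl-4,6-dimethoxyphenyl)methanol F5, and MnO2 in CH2Cl2 gives 2-ethyl-4,6-dimethoxybenzaldehyde F6.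
   - Lithium acetylide 3 (from 2 and n-BuLi) adds to F6 to give 5-[(tert-butyldimethylsilyl)oxy]-1-(2-ethyl-4,6-dimethoxyphenyl)pent-2-yn-1-ol F7, which DMP oxidises to 5-[(tert-butyldimethylsilyl)oxy]-1-(2-ethyl-4,6-dimethoxyphenyl)pent-2-yn-1-one F8.
   - One cycloaddition of F8 with 16 (toluene, 110–130 °C) should give the cyclohexadiene adduct {2-[2-(tert-butyldimethylsilyloxy)ethyl]-6,6-dimethoxy-4-(trimethylsilyloxy)cyclohexa-1,4-dien-1-yl}(2-ethyl-4,6-dimethoxyphenyl)methanone F9 and then, by loss of methanol, the aryl silyl ether {2-[2-(tert-butyldimethylsilyloxy)ethyl]-6-methoxy-4-(trimethylsilyloxy)phenyl}(2-ethyl-4,6-dimethoxyphenyl)methanone F10.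
   - Methanolysis gives the mono-phenol {2-[2-(tert-butyldimethylsilyloxy)ethyl]-4-hydroxy-6-methoxyphenyl}(2-ethyl-4,6-dimethoxyphenyl)methanone F11, and methylation as in step 9 gives 25.

2. Step 12 (with the aldehyde made in step 11). The basic dienolate may deprotonate the doubly activated benzylic C–H of the arylacetaldehyde instead of adding to the carbonyl group, and the aldehyde may close onto the neighbouring ketone or self-condense during handling. The fallback avoids the aldehyde altogether; it sets out from alcohol 26 and comes back at 31, so that steps 11–13 are bypassed.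
   - TEMPO (cat.)/PhI(OAc)2 in MeCN–water oxidises 26 to [2-(2-ethyl-4,6-dimethoxybenzoyl)-3,5-dimethoxyphenyl]acetic acid F12.
   - 1H-Benzotriazole/SOCl2 in CH2Cl2 converts F12 into 1-{[2-(2-ethyl-4,6-dimethoxybenzoyl)-3,5-dimethoxyphenyl]acetyl}-1H-benzotriazole F13.
   - Claisen-type C-acylation of excess lithium dienolate 29 with F13 (THF, −78 °C) should give keto-dioxinone 31 directly.

3. Step 15. Cleavage of the two ethers para to the ketone may be incomplete, or prolonged exposure to excess BBr3 at room temperature may induce Lewis-acid-promoted condensation of the pyranone with the chelated ketone. The fallback protects the para phenols as benzyl ethers so that the last step needs only BCl3 at low temperature; it sets out from diphenol 24 and comes back at target 34.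
   - BnBr/K2CO3 in DMF gives {4-(benzyloxy)-2-[2-(tert-butyldimethylsilyloxy)ethyl]-6-methoxyphenyl}[4-(benzyloxy)-2-ethyl-6-methoxyphenyl]methanone F14.
   - TBAF gives [4-(benzyloxy)-2-ethyl-6-methoxyphenyl][4-(benzyloxy)-2-(2-hydroxyethyl)-6-methoxyphenyl]methanone F15, and buffered DMP gives {5-(benzyloxy)-2-[4-(benzyloxy)-2-ethyl-6-methoxybenzoyl]-3-methoxyphenyl}acetaldehyde F16.
   - Dienolate 29 gives the aldol adduct 6-(3-{5-(benzyloxy)-2-[4-(benzyloxy)-2-ethyl-6-methoxybenzoyl]-3-methoxyphenyl}-2-hydroxypropyl)-2,2-dimethyl-4H-1,3-dioxin-4-one F17, and DMP gives 6-(3-{5-(benzyloxy)-2-[4-(benzyloxy)-2-ethyl-6-methoxybenzoyl]-3-methoxyphenyl}-2-oxopropyl)-2,2-dimethyl-4H-1,3-dioxin-4-one F18.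
   - Thermolysis in toluene passes through the acylketene 6-{5-(benzyloxy)-2-[4-(benzyloxy)-2-ethyl-6-methoxybenzoyl]-3-methoxyphenyl}hex-1-ene-1,3,5-trione F19 to 6-({5-(benzyloxy)-2-[4-(benzyloxy)-2-ethyl-6-methoxybenzoyl]-3-methoxyphenyl}methyl)-4-hydroxy-2H-pyran-2-one F20.
   - BCl3 with pentamethylbenzene as cation scavenger (CH2Cl2, −78 to 0 °C) should remove both benzyl groups and, by chelation-assisted cleavage, the two methyl ethers ortho to the ketone, giving 34.

Further compounds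
F1 | step 8 | ethyl 2-ethyl-6,6-dimethoxy-4-(trimethylsilyloxy)cyclohexa-1,4-diene-1-carboxylate | CCOC(=O)C1=C(CC)CC(O[Si](C)(C)C)=CC1(OC)OC
F2 | step 8 | ethyl 2-ethyl-6-methoxy-4-(trimethylsilyloxy)benzoate | CCOC(=O)c1c(OC)cc(O[Si](C)(C)C)cc1CC
F3 | step 8 | ethyl 2-ethyl-4-hydroxy-6-methoxybenzoate | CCOC(=O)c1c(OC)cc(O)cc1CC
F4 | step 8 | ethyl 2-ethyl-4,6-dimethoxybenzoate | CCOC(=O)c1c(OC)cc(OC)cc1CC
F5 | step 8 | (2-ethyl-4,6-dimethoxyphenyl)methanol | CCc1cc(OC)cc(OC)c1CO
F6 | step 8 | 2-ethyl-4,6-dimethoxybenzaldehyde | CCc1cc(OC)cc(OC)c1C=O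
F7 | step 8 | 5-[(tert-butyldimethylsilyl)oxy]-1-(2-ethyl-4,6-dimethoxyphenyl)pent-2-yn-1-ol (racemic) | CCc1cc(OC)cc(OC)c1C(O)C#CCCO[Si](C)(C)C(C)(C)C
F8 | step 8 | 5-[(tert-butyldimethylsilyl)oxy]-1-(2-ethyl-4,6-dimethoxyphenyl)pent-2-yn-1-one | CCc1cc(OC)cc(OC)c1C(=O)C#CCCO[Si](C)(C)C(C)(C)C
F9 | step 8 | {2-[2-(tert-butyldimethylsilyloxy)ethyl]-6,6-dimethoxy-4-(trimethylsilyloxy)cyclohexa-1,4-dien-1-yl}(2-ethyl-4,6-dimethoxyphenyl)methanone | CCc1cc(OC)cc(OC)c1C(=O)C1=C(CCO[Si](C)(C)C(C)(C)C)CC(O[Si](C)(C)C)=CC1(OC)OC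
F10 | step 8 | {2-[2-(tert-butyldimethylsilyloxy)ethyl]-6-methoxy-4-(trimethylsilyloxy)phenyl}(2-ethyl-4,6-dimethoxyphenyl)methanone | CCc1cc(OC)cc(OC)c1C(=O)c1c(OC)cc(O[Si](C)(C)C)cc1CCO[Si](C)(C)C(C)(C)C
F11 | step 8 | {2-[2-(tert-butyldimethylsilyloxy)ethyl]-4-hydroxy-6-methoxyphenyl}(2-ethyl-4,6-dimethoxyphenyl)methanone | CCc1cc(OC)cc(OC)c1C(=O)c1c(OC)cc(O)cc1CCO[Si](C)(C)C(C)(C)C
F12 | step 12 | [2-(2-ethyl-4,6-dimethoxybenzoyl)-3,5-dimethoxyphenyl]acetic acid | CCc1cc(OC)cc(OC)c1C(=O)c1c(OC)cc(OC)cc1CC(=O)O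
F13 | step 12 | 1-{[2-(2-ethyl-4,6-dimethoxybenzoyl)-3,5-dimethoxyphenyl]acetyl}-1H-benzotriazole | CCc1cc(OC)cc(OC)c1C(=O)c1c(OC)cc(OC)cc1CC(=O)n1nnc2ccccc12
F14 | step 15 | {4-(benzyloxy)-2-[2-(tert-butyldimethylsilyloxy)ethyl]-6-methoxyphenyl}[4-(benzyloxy)-2-ethyl-6-methoxyphenyl]methanone | CCc1cc(OCc2ccccc2)cc(OC)c1C(=O)c1c(OC)cc(OCc2ccccc2)cc1CCO[Si](C)(C)C(C)(C)C
F15 | step 15 | [4-(benzyloxy)-2-ethyl-6-methoxyphenyl][4-(benzyloxy)-2-(2-hydroxyethyl)-6-methoxyphenyl]methanone | CCc1cc(OCc2ccccc2)cc(OC)c1C(=O)c1c(OC)cc(OCc2ccccc2)cc1CCO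
F16 | step 15 | {5-(benzyloxy)-2-[4-(benzyloxy)-2-ethyl-6-methoxybenzoyl]-3-methoxyphenyl}acetaldehyde | CCc1cc(OCc2ccccc2)cc(OC)c1C(=O)c1c(OC)cc(OCc2ccccc2)cc1CC=O
F17 | step 15 | 6-(3-{5-(benzyloxy)-2-[4-(benzyloxy)-2-ethyl-6-methoxybenzoyl]-3-methoxyphenyl}-2-hydroxypropyl)-2,2-dimethyl-4H-1,3-dioxin-4-one (racemic) | CCc1cc(OCc2ccccc2)cc(OC)c1C(=O)c1c(OC)cc(OCc2ccccc2)cc1CC(O)CC1=CC(=O)OC(C)(C)O1
F18 | step 15 | 6-(3-{5-(benzyloxy)-2-[4-(benzyloxy)-2-ethyl-6-methoxybenzoyl]-3-methoxyphenyl}-2-oxopropyl)-2,2-dimethyl-4H-1,3-dioxin-4-one | CCc1cc(OCc2ccccc2)cc(OC)c1C(=O)c1c(OC)cc(OCc2ccccc2)cc1CC(=O)CC1=CC(=O)OC(C)(C)O1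
F19 | step 15 | 6-{5-(benzyloxy)-2-[4-(benzyloxy)-2-ethyl-6-methoxybenzoyl]-3-methoxyphenyl}hex-1-ene-1,3,5-trione | CCc1cc(OCc2ccccc2)cc(OC)c1C(=O)c1c(OC)cc(OCc2ccccc2)cc1CC(=O)CC(=O)C=C=O
F20 | step 15 | 6-({5-(benzyloxy)-2-[4-(benzyloxy)-2-ethyl-6-methoxybenzoyl]-3-methoxyphenyl}methyl)-4-hydroxy-2H-pyran-2-one | CCc1cc(OCc2ccccc2)cc(OC)c1C(=O)c1c(OC)cc(OCc2ccccc2)cc1Cc1cc(O)cc(=O)o1
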